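**Retrosynthetic overview**
- Both C(pyrone)–CH(CH3) bonds next to the ketone are cut. The target comes from the pyrone B zinc reagent and an α-bromo-α'-(pyrone A) ketone, which comes from the pyrone A zinc reagent and 2,4-dibromopentan-3-one. Each bond is made by a nickel-catalysed enantioconvergent Negishi coupling, with the ligand enantiomer switched between the two to reach the R,S relationship.
- Each pyronylzinc iodide comes from a 6-iodo-γ-pyrone, made by C–H zincation/iodination of the 6-unsubstituted γ-pyrone.
- Both γ-pyrone rings come from one common enaminone of pentan-3-one, C-acylated with hexanoyl or propanoyl chloride and cyclised.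
- The central C5 unit comes from dibromination of pentan-3-one.
- Ring order: pyrone A, then pyrone B, both before any coupling. No ring is formed afterwards, and the two base-labile α-stereocentres are created in the last two steps.

Assumption: the (S,S)-ligand, 2,6-bis[(4S)-4-phenyl-4,5-dihydro-1,3-oxazol-2-yl]pyridine ((S,S)-Ph-pybox), is taken to give the R centre (acyl > pyronyl > methyl); if the measured sense is opposite, the two ligand enantiomers are exchanged between steps 7 and 8.

**Step 1**
Reactants: 1 pentan-3-one; 2 N,N-dimethylformamide dimethyl acetal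
Product: 3 (E)-1-(dimethylamino)-2-methylpent-1-en-3-one
Conditions: neat, 110 °C (sealed tube), 48 h; distillation
Reagents that add atoms: none
Why: Aminomethylenation (enaminone formation) of the ketone α-methylene by the amide acetal is driven by loss of methanol, pentan-3-one has only one kind of α-position, and the E isomer is the stable one.

**Step 2**
Reactants: 3 (E)-1-(dimethylamino)-2-methylpent-1-en-3-one; 4 hexanoyl chloride
Product: 6 3,5-dimethyl-2-pentyl-4H-pyran-4-one, via C-acylated enaminone 5 (not isolated)
Conditions: 3 (2.1 equiv), LiN(SiMe3)2 (2.1 equiv), THF, −78 °C; 4 (1.0 equiv), −78 → −20 °C; then 3 M HCl, rt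
Reagents that add atoms: none
Why: In this enaminone acylation–cyclisation route to γ-pyrones the lithium enolate at the only enolisable α'-methylene is C-acylated by the acid chloride (Claisen-type; the second equivalent of enolate takes up the acidic diketone proton), and acid then makes the diketone enol oxygen add to the vinylogous amide carbon and expel dimethylamine (6-endo addition–elimination).

**Step 3**
Reactants: 6 3,5-dimethyl-2-pentyl-4H-pyran-4-one
Product: 8 2-iodo-3,5-dimethyl-6-pentyl-4H-pyran-4-one, via pyronylzinc chloride 7 (not isolated)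
Conditions: TMPZnCl·LiCl (TMP = 2,2,6,6-tetramethylpiperidide, 1.3 equiv), THF, 25 °C, 2 h; then I2 (1.5 equiv), 0 °C → rt; aq. Na2S2O3
Reagents that add atoms: iodine, II
Why: Deprotonative zincation with the hindered zinc amide takes the only ring C–H (C6, next to the ring oxygen and β to the carbonyl, the site metalated in chromones) without attacking the carbonyl, and iodinolysis of the C–Zn bond gives the iodide.

**Step 4**
Reactants: 3 (E)-1-(dimethylamino)-2-methylpent-1-en-3-one; 9 propanoyl chloride
Product: 11 2-ethyl-3,5-dimethyl-4H-pyran-4-one, via C-acylated enaminone 10 (not isolated)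
Conditions: 3 (2.1 equiv), LiN(SiMe3)2 (2.1 equiv), THF, −78 °C; 9 (1.0 equiv), −78 → −20 °C; then 3 M HCl, rt
Reagents that add atoms: none
Why: The same enolate C-acylation (Claisen-type) and acid-induced 6-endo addition–elimination as in step 2 builds pyrone B.

**Step 5**
Reactants: 11 2-ethyl-3,5-dimethyl-4H-pyran-4-one
Product: 13 2-ethyl-6-iodo-3,5-dimethyl-4H-pyran-4-one, via pyronylzinc chloride 12 (not isolated)
Conditions: TMPZnCl·LiCl (1.3 equiv), THF, 25 °C, 2 h; then I2 (1.5 equiv), 0 °C → rt; aq. Na2S2O3
Reagents that add atoms: iodine, II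
Why: Deprotonative zincation of the single ring C–H followed by iodinolysis, as in step 3.

**Step 6**
Reactants: 1 pentan-3-one
Product: 14 2,4-dibromopentan-3-one (meso/dl mixture)
Conditions: Br2 (2.05 equiv), PBr3 (cat.), neat, −10 → 0 °C; vacuum distillation, used fresh
Reagents that add atoms: bromine, BrBr
Why: Acid-catalysed enol bromination puts the second bromine on the unbrominated α'-side, and the meso/dl ratio does not matter because both C–Br carbons are later converted through planar radicals.

**Step 7**
Reactants: 8 2-iodo-3,5-dimethyl-6-pentyl-4H-pyran-4-one; 14 2,4-dibromopentan-3-one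
Product: 16 (4R)-2-bromo-4-(3,5-dimethyl-4-oxo-6-pentyl-4H-pyran-2-yl)pentan-3-one (C2 epimer mixture), via pyronylzinc iodide 15 (not isolated)
Conditions: 8, Zn dust, LiCl, THF, 25 °C (gives 15, decanted from excess zinc); then 14 (3 equiv), NiCl2·glyme (10 mol%), (S,S)-Ph-pybox (13 mol%), glyme/THF, −30 °C, 24 h; pH 7 phosphate buffer at −30 °C; excess 14 recovered
Reagents that add atoms: none
Why: Proposed new method: a nickel/pybox-catalysed enantioconvergent Negishi coupling with a zincated γ-pyrone as nucleophile and one C–Br bond of a dialkyl α,α'-dibromoketone as electrophile, in which the monovalent nickel–pyronyl complex abstracts bromine from either epimer of 14 to give a planar α-acyl radical, the radical is captured at divalent nickel, and reductive elimination from the trivalent nickel(pyronyl)(alkyl) complex forms the C(sp2)–C(sp3) bond with the ligand fixing the R configuration, while the excess of 14 keeps the second C–Br bond for step 8; the closest known reaction type is the Ni/pybox-catalysed stereoconvergent Negishi arylation of racemic α-bromoketones with arylzinc iodides, shown for aryl alkyl ketones and simple arylzincs.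

**Step 8**
Reactants: 13 2-ethyl-6-iodo-3,5-dimethyl-4H-pyran-4-one; 16 (4R)-2-bromo-4-(3,5-dimethyl-4-oxo-6-pentyl-4H-pyran-2-yl)pentan-3-one
Product: 18 (2R,4S)-2-(3,5-dimethyl-4-oxo-6-pentyl-4H-pyran-2-yl)-4-(6-ethyl-3,5-dimethyl-4-oxo-4H-pyran-2-yl)pentan-3-one, via pyronylzinc iodide 17 (not isolated)
Conditions: 13, Zn dust, LiCl, THF, 25 °C (gives 17, 1.5 equiv, decanted from excess zinc); then 16, NiCl2·glyme (10 mol%), (R,R)-Ph-pybox (13 mol%), glyme/THF, −30 °C, 24 h; pH 7 phosphate buffer at −30 °C; fast chromatography on pH 7-buffered silica, then HPLC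
Reagents that add atoms: none
Why: Proposed new method: the same nickel/pybox enantioconvergent Negishi manifold run with the mirror-image ligand on the α-bromo-α'-pyronyl ketone 16, in which radical formation and C–C bond formation occur only at the C–Br carbon (both epimers converge on S under catalyst control) while the R centre from step 7 is a spectator because the amine-free arylzinc iodide at −30 °C does not enolise the ketone, and the independent setting of the two centres sends most of the minor enantiomer of each coupling into the separable (2R,4R)/(2S,4S) diastereomers (Horeau amplification); the closest known reaction type is again the Ni-catalysed enantioconvergent Negishi α-arylation of racemic α-bromoketones.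

**Compound list**
1 | pentan-3-one | CCC(=O)CC | starting material
2 | N,N-dimethylformamide dimethyl acetal | COC(OC)N(C)C | starting material
3 | (E)-1-(dimethylamino)-2-methylpent-1-en-3-one | CCC(=O)/C(C)=C/N(C)C | intermediate
4 | hexanoyl chloride | CCCCCC(=O)Cl | starting material
5 | (E)-1-(dimethylamino)-2,4-dimethyldec-1-ene-3,5-dione (racemic at C4, present as its lithium enolate) | CCCCCC(=O)C(C)C(=O)/C(C)=C/N(C)C | intermediate
6 | 3,5-dimethyl-2-pentyl-4H-pyran-4-one | CCCCCc1occ(C)c(=O)c1C | intermediate
7 | chloro(3,5-dimethyl-4-oxo-6-pentyl-4H-pyran-2-yl)zinc (LiCl complex) | CCCCCc1oc([Zn]Cl)c(C)c(=O)c1C | intermediate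
8 | 2-iodo-3,5-dimethyl-6-pentyl-4H-pyran-4-one | CCCCCc1oc(I)c(C)c(=O)c1C | intermediate
9 | propanoyl chloride | CCC(=O)Cl | starting material
10 | (E)-1-(dimethylamino)-2,4-dimethylhept-1-ene-3,5-dione (racemic at C4, present as its lithium enolate) | CCC(=O)C(C)C(=O)/C(C)=C/N(C)C | intermediate
11 | 2-ethyl-3,5-dimethyl-4H-pyran-4-one | CCc1occ(C)c(=O)c1C | intermediate
12 | chloro(6-ethyl-3,5-dimethyl-4-oxo-4H-pyran-2-yl)zinc (LiCl complex) | CCc1oc([Zn]Cl)c(C)c(=O)c1C | intermediate
13 | 2-ethyl-6-iodo-3,5-dimethyl-4H-pyran-4-one | CCc1oc(I)c(C)c(=O)c1C | intermediate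
14 | 2,4-dibromopentan-3-one (meso/dl mixture) | CC(Br)C(=O)C(C)Br | intermediate
15 | (3,5-dimethyl-4-oxo-6-pentyl-4H-pyran-2-yl)(iodo)zinc | CCCCCc1oc([Zn]I)c(C)c(=O)c1C | intermediate
16 | (4R)-2-bromo-4-(3,5-dimethyl-4-oxo-6-pentyl-4H-pyran-2-yl)pentan-3-one (C2 epimer mixture) | CCCCCc1oc([C@@H](C)C(=O)C(C)Br)c(C)c(=O)c1C | intermediate
17 | (6-ethyl-3,5-dimethyl-4-oxo-4H-pyran-2-yl)(iodo)zinc | CCc1oc([Zn]I)c(C)c(=O)c1C | intermediate
18 | (2R,4S)-2-(3,5-dimethyl-4-oxo-6-pentyl-4H-pyran-2-yl)-4-(6-ethyl-3,5-dimethyl-4-oxo-4H-pyran-2-yl)pentan-3-one | CCCCCc1oc([C@@H](C)C(=O)[C@@H](C)c2oc(CC)c(C)c(=O)c2C)c(C)c(=O)c1C | target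

**Totals**
Total step count: 8. Longest linear sequence: 5 steps (steps 1, 2, 3, 7, 8).

**Steps most likely to fail**

Step 7 (proposed coupling). The risks are:
- the pyronylzinc iodide has a flanking methyl group and may transmetalate slowly;
- iodide or low-valent nickel may strip both bromines from 14 (oxyallyl or Favorskii-type loss);
- the level and sense of induction are untested.

The fallback uses known chemistry only, sets out from 8 (with 9 and 13) and comes back at 18. Propanoyl chloride 9 N-acylates lithiated (4R)-4-benzyl-1,3-oxazolidin-2-one (n-BuLi, THF, −78 °C) to give (4R)-4-benzyl-3-propanoyl-1,3-oxazolidin-2-one F1. NaN(SiMe3)2 and then Me3SiCl give its Z-configured O-trimethylsilyl ketene N,O-acetal F2. Pd(dba)2/P(t-Bu)3 with ZnF2 (DMF, 80 °C) arylates F2 with 8 under auxiliary control to give the (2R)-2-pyronylpropanoyl imide F3, purified to one diastereomer. LiBH4 (THF/MeOH, 0 °C) removes the auxiliary and gives the primary alcohol F4, whose stereocentre is no longer next to a carbonyl. Dess–Martin periodinane gives the aldehyde F5, used at once. In parallel 13 is ethylated (Et2Zn, Pd(dppf)Cl2, THF) to 2,6-diethyl-3,5-dimethyl-4H-pyran-4-one F6. Lateral lithiation of F6 (LiN(SiMe3)2, THF, −78 °C) and addition to F5 give the carbinol F7. Buffered Dess–Martin oxidation then gives 18 together with its (2R,4R) epimer, which is removed by HPLC. This route gives up catalyst control at the second centre and pays with a diastereomer separation.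

Step 8 (proposed coupling). The risks are:
- a mismatched pairing of the mirror-image ligand with the existing R centre;
- epimerisation of either α-pyronyl ketone centre during reaction or work-up;
- Favorskii-type loss of HBr from 16.

The fallback uses known chemistry only, sets out from 16 (with 13) and comes back at 18; it reverses the polarity. Zn dust/Me3SiCl/TMEDA (Et2O, 0 °C) converts the C–Br bond of 16 regiospecifically into the trimethylsilyl enol ether F8. Pd(OAc)2/P(t-Bu)3 with Bu3SnF (toluene, 60 °C) then arylates F8 with iodide 13. This gives 18 and its (2R,4R) epimer without control at C4, and the two are separated by HPLC.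

Step 3 (the same question arises in step 5 and is judged with it). The risk is lateral zincation at the α-CH2 of the C2 alkyl chain (vinylogous to the carbonyl) instead of ring C6–H.

The fallback sets out from 6 and comes back at 8 (and likewise from 11 to 13). Iridium-catalysed C–H borylation ([Ir(OMe)(cod)]2, 4,4'-di-tert-butyl-2,2'-bipyridine, B2pin2, THF, 80 °C) acts only on the sp2 C–H. It gives 3,5-dimethyl-2-pentyl-6-(pinacolboryl)-4H-pyran-4-one F9, and from 11 the ethyl analogue 2-ethyl-3,5-dimethyl-6-(pinacolboryl)-4H-pyran-4-one F10. Iododeboronation with NaI and TsN(Cl)Na (chloramine-T) in THF/H2O returns 8 and 13.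

**Further compounds**
F1 | step 7 | (4R)-4-benzyl-3-propanoyl-1,3-oxazolidin-2-one | CCC(=O)N1[C@H](Cc2ccccc2)COC1=O
F2 | step 7 | (4R)-4-benzyl-3-[(1Z)-1-(trimethylsilyloxy)prop-1-en-1-yl]-1,3-oxazolidin-2-one | C/C=C(\O[Si](C)(C)C)N1[C@H](Cc2ccccc2)COC1=O
F3 | step 7 | (4R)-4-benzyl-3-[(2R)-2-(3,5-dimethyl-4-oxo-6-pentyl-4H-pyran-2-yl)propanoyl]-1,3-oxazolidin-2-one | CCCCCc1oc([C@@H](C)C(=O)N2[C@H](Cc3ccccc3)COC2=O)c(C)c(=O)c1C
F4 | step 7 | 2-[(2S)-1-hydroxypropan-2-yl]-3,5-dimethyl-6-pentyl-4H-pyran-4-one | CCCCCc1oc([C@@H](C)CO)c(C)c(=O)c1C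
F5 | step 7 | (2R)-2-(3,5-dimethyl-4-oxo-6-pentyl-4H-pyran-2-yl)propanal | CCCCCc1oc([C@@H](C)C=O)c(C)c(=O)c1C
F6 | step 7 | 2,6-diethyl-3,5-dimethyl-4H-pyran-4-one | CCc1oc(CC)c(C)c(=O)c1C
F7 | step 7 | 2-[(2S)-4-(6-ethyl-3,5-dimethyl-4-oxo-4H-pyran-2-yl)-3-hydroxypentan-2-yl]-3,5-dimethyl-6-pentyl-4H-pyran-4-one (epimer mixture at C3 and C4) | CCCCCc1oc([C@@H](C)C(O)C(C)c2oc(CC)c(C)c(=O)c2C)c(C)c(=O)c1C
F8 | step 8 | 3,5-dimethyl-2-pentyl-6-[(2R)-3-(trimethylsilyloxy)pent-3-en-2-yl]-4H-pyran-4-one (E/Z mixture) | CCCCCc1oc([C@@H](C)C(O[Si](C)(C)C)=CC)c(C)c(=O)c1C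
F9 | step 3 | 3,5-dimethyl-2-pentyl-6-(4,4,5,5-tetramethyl-1,3,2-dioxaborolan-2-yl)-4H-pyran-4-one | CCCCCc1oc(B2OC(C)(C)C(C)(C)O2)c(C)c(=O)c1C
F10 | step 3 | 2-ethyl-3,5-dimethyl-6-(4,4,5,5-tetramethyl-1,3,2-dioxaborolan-2-yl)-4H-pyran-4-one | CCc1oc(B2OC(C)(C)C(C)(C)O2)c(C)c(=O)c1C
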